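**Assumption:** the target is taken in the open para-quinone methide form of its SMILES. The isomer in which the ortho hydroxyl of ring D is bonded to Cq is assumed to return to this form through the common triaryl carbocation under mildly acidic conditions, so the end game releases the product from weakly acidic medium.

## Structural features

Selaginellin F has a benzene ring A with four contiguous substituents: C1 carries the quinone methide carbon Cq, C2 the 2,4-dihydroxyphenyl ring D, C5 a hydroxymethyl group and C6 a (4-hydroxyphenyl)ethynyl group, while C3 and C4 are CH. Cq is the exocyclic carbon of a para-quinone methide; it joins ring A, a 4-hydroxyphenyl ring and a cyclohexa-2,5-dienone ring, and the last two are interchanged by tautomerism. Because the dienone ring is symmetric, the exocyclic double bond has no E/Z isomers and the molecule has no stereocentre, so no neighbouring stereocentres need to be related. The fragile parts are the quinone methide (electrophilic at Cq towards 1,6-addition), the ortho hydroxyl of ring D (within reach of Cq for closure of a six-membered ether), the diarylalkyne between Cq and CH2OH (no hydrogenation, no hot base), the benzylic alcohol and five acidic hydroxyls. The real difficulty is the 1,2,3,4-tetrasubstituted ring A, whose most hindered position C1 must bear a triaryl-substituted carbon between an aryl ring and an alkyne. The key step uses the fact that Cq and the ortho oxygen of ring D can be joined as a lactone (a 6H-benzo[c]chromen-6-one). In that form C2, C3 and C4 of ring A with ring D and its ortho oxygen are C4, C3, C2 and the benzo ring of a chromone, and Cq, C1, C6, C5 and the CH2O carbon are the ester carbon, C2, C3, C4 and C5 of a 5-oxygenated 3-oxopentanoate. Ring A is therefore made, not substituted, and the oxygen that the ring synthesis leaves at C6 becomes the handle for the alkyne.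

## Logic of the disconnections

**25 back to 23 (through 24).** No skeletal bond is cut: the exocyclic Cq=C bond goes back to a C–OH bond and five O–H bonds go back to O–Si bonds. The quinone methide is the most sensitive group, and a carbinol with two para-oxygenated aryl groups loses water under mild acid, so it can appear last. The gain is that Cq is never electrophilic during the route and only one kind of protecting group is carried. The demand is that five silyl ethers, one of them primary alkyl, fall in one buffered fluoride operation and that the product is released from weakly acidic medium.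

**23 back to 18 and two equivalents of 21 (from 20, from 19).** Both Cq–aryl bonds are cut. The two aryl groups are identical, so Cq can be an acyl carbon that takes the same nucleophile twice; in 18 the ring D oxygen is at once the leaving group and protected. Two rings are removed, and 21 needs only O-silylation of 19 and halogen–lithium exchange of 20. The forward step must push the second addition onto a ketone flanked by an aryl ring and an alkyne, and the aryl silyl ethers and the alkyne must ignore the organolithium.

**18 back to 13 and 17; 13 back to 12; 17 back through 16 and 15 to 14.** The C6–C(sp) bond is cut. The oxygen on C6 of 12 is ortho to the lactone carbonyl, so its sulfonate in 13 is activated for oxidative addition. This removes the diarylalkyne and leaves a terminal alkyne that comes from 14 in three routine operations. The coupling must succeed at a position with two ortho substituents and spare the lactone and the silyl ethers.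

**12 back to 2 and 9 (key disconnection).** Ring A bonds C4–C5 and C1–C2 and the lactone C–O bond are cut. Ring A and the lactone ring are exchanged for a chromone and an acyclic diene, and all four substituent positions of ring A come out differentiated. The atom mapping was checked in both directions: chromone C2, C3, C4 become ring A C4, C3, C2; diene C4, C3, C2 become ring A C5, C6, C1; the chromone 7-oxygen ends para to the biaryl bond. The structures of 2, 9 and 12 are consistent with it and need no correction of connectivity. The forward step requires attack through the terminal carbon of 9, and ring closure must be faster than loss of the silyloxy group β to the ketone. The bulky triisopropylsilyl group on the CH2O oxygen is kept for that reason.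

**9 back through 7 and 6 to 5, and 5 back to 3.** Two O–Si bonds of the diene, the O–Si bond of the primary ether and the bond between the terminal carbon and the CH2O carbon are cut. The γ-carbon of the dianion of 3 is its most nucleophilic site and accepts a one-carbon aldehyde. The gain is a commercial four-carbon keto ester. The demands are mono-hydroxymethylation and a γ-deprotonation of 7 that does not expel the β-silyloxy group, which is why the dienolate is trapped as it forms.

**2 back to 1.** Only the O–Si bond is cut. The bulky aryl silyl ether tolerates the silyl triflate, the amine in ethanol, the palladium coupling and the aryllithium, and leaves in the final fluoride step with the others.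

## Other disconnections considered

**Alternative 1:** The cut goes through the biaryl bond C2–ring D and the bond C1–Cq at once; ring A is an intact benzene functionalised through a strained C1–C2 triple bond.
- Forward key step: LiN(C9H18) (lithium 2,2,6,6-tetramethylpiperidide) removes the C1 proton of aryl chloride A2 and LiCl is lost. The aryllithium A3 adds at C2 and the new C1 carbanion is captured by benzophenone A4, which gives the fully protected carbinol A1. One acid treatment would then free all hydroxyls and form the quinone methide.
- In its favour: three simple fragments give the whole skeleton in one flask, and the inductive pull of the sp carbon at C6 should steer the nucleophile to the remote C2. The ring D ortho oxygen stays protected in A1, so addition to the carbonyl cannot stall at a cyclic hemiketal.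
- Against it: two selectivities rest on kinetics and not on connectivity. C1–H competes with C3–H, the benzylic CH2 and the positions ortho to the methoxymethoxy groups as sites of lithiation. The amide base competes with A3 for the strained bond, the excess of A3 this requires also consumes A4, and the congested 2,6-disubstituted aryllithium must still add to a diaryl ketone.
- Comparison: the chosen plan builds ring A and fixes all four positions by the bonding of its precursors, whereas this plan substitutes ring A. Mechanistically it is one organolithium cascade of high functional density against separate, individually precedented polar steps. On step economy (an estimated seven to eight operations against fourteen) and on the protected ring D oxygen at the carbinol stage this alternative is the better plan; the end games are equal, one global deprotection each.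

**Alternative 2:** The cut goes through three bonds of ring A (C1–C2, C3–C4, C5–C6); ring A arises from three triple bonds, two of them tied by the ester that becomes the lactone.
- Forward key step: with CpCo(CO)2 under irradiation the two ester-linked triple bonds of diynoate A6 couple at cobalt (bond C1–C2, lactone ring) and the silylated propargyl ether A7 is inserted (bonds C3–C4 and C5–C6). The product is A5, which corresponds to 18 with an additional trimethylsilyl group on C4. Protodesilylation, double aryllithium addition and deprotection would follow.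
- In its favour: ring A, the lactone ring and the alkyne on C6 arrive together. No sulfonate formation and no palladium coupling at the hindered C6 position are needed, and on this point it is the better plan. The conditions are neutral and the intramolecular C1–C2 bond is regiochemically fixed, which is the equal of the chosen plan.
- Against it: A6 contains a conjugated diyne, so the metal can engage the wrong triple bond, and A5 still carries an alkyne that can react further. The orientation of A7 is set only by steric preference. The aryl alkynoate ester and the 2-ethynylphenol part of A6 are sensitive and need a separate diyne synthesis, and a hindered aryl–silicon bond must later be cleaved without loss of the acid-labile groups.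
- Comparison: both plans make ring A de novo with the same lactone bridge. In the chosen plan the polarity of the two partners allows one outcome; here several metallacycle pathways compete. Step economy should be about equal, since the steps saved after the key step are spent on A6 and on the desilylation.

**Alternative 3:** The cut goes through four bonds of ring D; ring A is the preformed scaffold with a diazo enone side chain on C2.
- Forward key step: irradiation of diazo enone A9 causes a Wolff rearrangement; the resulting ketene function adds tert-butoxyethyne A10 in a (2+2) step, and on warming 4π opening and 6π closure give the resorcinol ring of A8. Double aryllithium addition to the methyl ester and deprotection by fluoride and acid would follow.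
- In its favour: the regiochemistry of ring D is unambiguous and its two oxygens come out differentiated (free ortho hydroxyl, para tert-butyl ether), which is the equal of the chosen plan. The biaryl bond needs no cross-coupling, the conditions are free of acid and base, and the ester on C1 and the alkyne on C6 are in place before the key step.
- Against it: the strongest step is spent on the simplest ring, which could be bought as a resorcinol derivative. The real problem, the contiguously tetrasubstituted ring A with ester, alkyne, CH2OSi and an (E)-enone chain, is moved into A9 and would need a long stepwise arene synthesis. The diarylalkyne absorbs in the region used for photolysis, the carbene or the diazo group can react with the alkyne or the enone, and A10 is volatile and sensitive. The free phenol of A8 next to the ester should lactonise to the same type of lactone as 18, so the end game converges with the chosen one, with an extra acid step for the tert-butyl ether.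
- Comparison: the chosen plan builds the hard ring A, this plan builds the easy ring D. Its pericyclic cascade is as well defined mechanistically as the polar domino. Step economy is clearly worse, estimated at more than sixteen steps.

Key step: step 6

## Route

Step 1
Reactants: 1 7-hydroxy-4H-chromen-4-one
Product: 2 7-(triisopropylsilyloxy)-4H-chromen-4-one
Conditions: i-Pr3SiCl (1.2 equiv), imidazole (2.5 equiv), DMF, 0 → 20 °C
Reagents that add atoms: chlorotriisopropylsilane, CC(C)[Si](Cl)(C(C)C)C(C)C
Why: Imidazole-mediated O-silylation of a phenol; the pyranone is inert to these conditions and the bulky aryl silyl ether should survive the silyl triflate, amine in ethanol, palladium coupling and aryllithium that follow.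

Step 2
Reactants: 3 methyl acetoacetate
Product: 5 methyl 5-hydroxy-3-oxopentanoate, via acetoacetate dianion 4 (not isolated)
Conditions: NaH (1.1 equiv), THF, 0 °C; n-BuLi (1.05 equiv), 0 °C; CH2O (gas from cracked paraformaldehyde, 1.0 equiv), −78 → −20 °C; aq. HCl to pH 5, 0 °C
Reagents that add atoms: formaldehyde, C=O
Why: Aldol addition of the 1,3-dianion of a β-keto ester, which reacts at its more basic γ-carbon; the remaining keto ester enolate holds the adduct until the cold acidic quench, and no excess of formaldehyde is used so that a second hydroxymethylation is avoided.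

Step 3
Reactants: 5 methyl 5-hydroxy-3-oxopentanoate
Product: 6 methyl 3-oxo-5-(triisopropylsilyloxy)pentanoate
Conditions: i-Pr3SiCl (1.1 equiv), imidazole (2.2 equiv), CH2Cl2, 0 → 20 °C
Reagents that add atoms: chlorotriisopropylsilane, CC(C)[Si](Cl)(C(C)C)C(C)C
Why: Selective silylation of the primary alcohol; the hindered chlorosilane does not silylate the keto ester under imidazole conditions, and the bulky silyl ether is a poor leaving group for the β-elimination that threatens later steps.

Step 4
Reactants: 6 methyl 3-oxo-5-(triisopropylsilyloxy)pentanoate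
Product: 7 methyl (2Z)-5-(triisopropylsilyloxy)-3-(trimethylsilyloxy)pent-2-enoate
Conditions: Me3SiCl (1.5 equiv), NEt3 (1.6 equiv), toluene, 20 °C, 48 h; filtration under argon
Reagents that add atoms: chlorotrimethylsilane, C[Si](C)(C)Cl
Why: Amine-mediated O-silylation of the enol of a β-keto ester, the first stage of the standard two-stage preparation of 1,3-bis(silyl enol ethers); the double-bond geometry (drawn Z) is of no consequence because it is lost later.

Step 5
Reactants: 7 methyl (2Z)-5-(triisopropylsilyloxy)-3-(trimethylsilyloxy)pent-2-enoate
Product: 9 (1Z,3Z)-1-methoxy-1,3-bis(trimethylsilyloxy)-5-(triisopropylsilyloxy)penta-1,3-diene, via lithium dienolate 8 (not isolated)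
Conditions: Me3SiCl (1.8 equiv), then LiN(i-Pr)2 (1.5 equiv, commercial solution), THF, −78 °C (in situ trapping), → 20 °C; pentane, filtration under argon; used at once
Reagents that add atoms: chlorotrimethylsilane, C[Si](C)(C)Cl
Why: γ-Deprotonation of the silyloxy enoate and O-silylation of the ester dienolate, the second stage of the bis(silyl enol ether) synthesis; the low temperature and the silyl chloride already present keep the dienolate from expelling the β-silyloxy group. Either geometry of the two double bonds serves, since both are consumed in step 6.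

Step 6
Reactants: 2 7-(triisopropylsilyloxy)-4H-chromen-4-one; 9 (1Z,3Z)-1-methoxy-1,3-bis(trimethylsilyloxy)-5-(triisopropylsilyloxy)penta-1,3-diene
Product: 12 7-hydroxy-3-(triisopropylsilyloxy)-8-[(triisopropylsilyloxy)methyl]-6H-benzo[c]chromen-6-one, via silyloxybenzopyrylium triflate 10 (not isolated), via chromanone keto ester 11 (not isolated)
Conditions: Me3SiOTf (1.3 equiv), CH2Cl2, 20 °C, 1 h; 9 (1.5 equiv), 0 → 20 °C, 12 h; 1 M aq. HCl, 0 °C; then NEt3 (2 equiv), EtOH, 20 °C, 12 h
Reagents that add atoms: none
Why: Me3SiOTf silylates the chromone carbonyl of 2 to give the benzopyrylium salt 10, whose C2 accepts the terminal carbon of 9 (the most nucleophilic site of a 1,3-bis(silyloxy)diene) in a vinylogous Mukaiyama–Michael addition; hydrolysis gives 11 and so forms ring A bond C4–C5. NEt3 in ethanol then deprotonates C3 of the chromanone and expels the aryl oxide (retro-oxa-Michael, E1cB); the doubly activated central carbon of the keto ester adds to the liberated aryl ketone, and loss of water and enolisation aromatise ring A (bond C1–C2). The freed phenoxide is acylated by the methyl ester with loss of methanol and closes the lactone. The closest known reaction type is this same Me3SiOTf-mediated condensation of chromones with 1,3-bis(silyl enol ethers), including dienes substituted at the terminal carbon, followed by the amine-induced retro-Michael, aldol and lactonisation sequence to 7-hydroxy-6H-benzo[c]chromen-6-ones. Ring A closes by a 6-(enolendo)-exo-trig aldol addition followed by dehydration, the pyranone ring by a 6-exo-trig acyl substitution that the ortho,ortho' placement on the biaryl favours. No stereocentre remains, since the two transient ones of 11 and both diene geometries are erased by aromatisation. The step needs terminal-carbon and not central-carbon attack and 1,4- and not 1,2-addition, which the silyl dienol ether and the silyloxy group on C4 of 10 secure; it also needs ring closure to outrun loss of silanol from the β-silyloxy ketone, which the bulky i-Pr3Si group, the weak amine base and the irreversible aromatisation should ensure.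

Step 7
Reactants: 12 7-hydroxy-3-(triisopropylsilyloxy)-8-[(triisopropylsilyloxy)methyl]-6H-benzo[c]chromen-6-one
Product: 13 6-oxo-3-(triisopropylsilyloxy)-8-[(triisopropylsilyloxy)methyl]-6H-benzo[c]chromen-7-yl trifluoromethanesulfonate
Conditions: Tf2O (1.5 equiv), pyridine (3 equiv), CH2Cl2, −78 → 0 °C
Reagents that add atoms: trifluoromethanesulfonic anhydride, O=S(=O)(OS(=O)(=O)C(F)(F)F)C(F)(F)F
Why: O-Sulfonylation of a phenol; the hydroxyl is hydrogen-bonded to the lactone carbonyl and flanked by CH2OSi, hence the excess of anhydride, while the silyl ethers and the lactone are inert to the pyridine-buffered reagent.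

Step 8
Reactants: 14 4-iodophenol
Product: 15 (4-iodophenoxy)triisopropylsilane
Conditions: i-Pr3SiCl (1.1 equiv), imidazole (2.2 equiv), DMF, 20 °C
Reagents that add atoms: chlorotriisopropylsilane, CC(C)[Si](Cl)(C(C)C)C(C)C
Why: Routine phenol silylation; the same silyl group is used on every oxygen so that one fluoride operation ends the synthesis.

Step 9
Reactants: 15 (4-iodophenoxy)triisopropylsilane
Product: 16 triisopropyl{4-[(trimethylsilyl)ethynyl]phenoxy}silane
Conditions: Me3SiC≡CH (1.2 equiv), PdCl2(PPh3)2 (2 mol %), CuI (4 mol %), NEt3, THF, 20 °C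
Reagents that add atoms: ethynyltrimethylsilane, C#C[Si](C)(C)C
Why: Sonogashira coupling of an aryl iodide at room temperature; the C-silyl group prevents double coupling.

Step 10
Reactants: 16 triisopropyl{4-[(trimethylsilyl)ethynyl]phenoxy}silane
Product: 17 (4-ethynylphenoxy)triisopropylsilane
Conditions: K2CO3 (0.2 equiv), MeOH/THF (1:1), 0 °C, monitored
Reagents that add atoms: none
Why: Methanolysis of the alkynyl C–Si bond under catalytic carbonate; the hindered aryl O–Si(i-Pr)3 bond is far slower to cleave than the C–SiMe3 bond at 0 °C.

Step 11
Reactants: 13 6-oxo-3-(triisopropylsilyloxy)-8-[(triisopropylsilyloxy)methyl]-6H-benzo[c]chromen-7-yl trifluoromethanesulfonate; 17 (4-ethynylphenoxy)triisopropylsilane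
Product: 18 3-(triisopropylsilyloxy)-8-[(triisopropylsilyloxy)methyl]-7-{[4-(triisopropylsilyloxy)phenyl]ethynyl}-6H-benzo[c]chromen-6-one
Conditions: 17 (1.5 equiv), PdCl2(PPh3)2 (5 mol %), CuI (10 mol %), Bu4NI (1.5 equiv), NEt3/DMF (1:4), 70 °C, degassed
Reagents that add atoms: none
Why: Sonogashira coupling of an aryl triflate that the ortho lactone carbonyl activates towards oxidative addition of zerovalent palladium; the iodide additive assists the triflate coupling, and the lactone and silyl ethers tolerate the amine at this temperature.

Step 12
Reactants: 19 4-bromophenol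
Product: 20 (4-bromophenoxy)triisopropylsilane
Conditions: i-Pr3SiCl (1.1 equiv), imidazole (2.2 equiv), DMF, 20 °C
Reagents that add atoms: chlorotriisopropylsilane, CC(C)[Si](Cl)(C(C)C)C(C)C
Why: Routine phenol silylation; a para silyl ether cannot undergo silyl migration to the lithiated carbon and is stable to the exchange reagent at −78 °C.

Step 13
Reactants: 20 (4-bromophenoxy)triisopropylsilane; 18 3-(triisopropylsilyloxy)-8-[(triisopropylsilyloxy)methyl]-7-{[4-(triisopropylsilyloxy)phenyl]ethynyl}-6H-benzo[c]chromen-6-one
Product: 23 {6-[2-hydroxy-4-(triisopropylsilyloxy)phenyl]-3-[(triisopropylsilyloxy)methyl]-2-{[4-(triisopropylsilyloxy)phenyl]ethynyl}phenyl}bis[4-(triisopropylsilyloxy)phenyl]methanol, via aryllithium 21 (not isolated), via lithium phenolate ketone 22 (not isolated)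
Conditions: 20 (3.2 equiv), n-BuLi (3.0 equiv), THF, −78 °C, 30 min; 18 (1.0 equiv), −78 → 0 °C; sat. aq. NH4Cl, 0 °C; filtration through NEt3-deactivated silica, used crude
Reagents that add atoms: none
Why: Bromine–lithium exchange, then double addition of an aryllithium to an aryl ester: the first adduct collapses with loss of the ring D phenoxide to ketone 22, and the second addition gives the tertiary alkoxide. There is no enolisable position, and the silyl ethers and the diarylalkyne do not react with the aryllithium at or below 0 °C.

Step 14
Reactants: 23 {6-[2-hydroxy-4-(triisopropylsilyloxy)phenyl]-3-[(triisopropylsilyloxy)methyl]-2-{[4-(triisopropylsilyloxy)phenyl]ethynyl}phenyl}bis[4-(triisopropylsilyloxy)phenyl]methanol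
Product: 25 selaginellin F (4-[{6-(2,4-dihydroxyphenyl)-3-(hydroxymethyl)-2-[(4-hydroxyphenyl)ethynyl]phenyl}(4-hydroxyphenyl)methylidene]cyclohexa-2,5-dien-1-one), via desilylated carbinol 24 (not isolated)
Conditions: Bu4NF (8 equiv), AcOH (8 equiv), THF, 0 → 20 °C; then 1 M aq. HCl, 20 °C, 15 min; work-up at pH 5–6
Reagents that add atoms: none
Why: Fluoride cleavage of the four aryl silyl ethers and the primary silyl ether, buffered with acetic acid so that no alkoxide or free phenoxide persists beside the alkyne and Cq. The bis(4-hydroxyphenyl)carbinol then ionises under mild acid to a stabilised triaryl carbocation that loses a phenolic proton to give the para-quinone methide (fuchsone-type dehydration); no stereocentre is formed.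

## Compound list

1 | 7-hydroxy-4H-chromen-4-one | O=c1ccoc2cc(O)ccc12 | starting material
2 | 7-(triisopropylsilyloxy)-4H-chromen-4-one | O=c1ccoc2cc(O[Si](C(C)C)(C(C)C)C(C)C)ccc12 | intermediate
3 | methyl acetoacetate | COC(=O)CC(C)=O | starting material
4 | sodium lithium 1,3-dianion of methyl acetoacetate | [Na+].[Li+].COC([O-])=CC([O-])=C | intermediate
5 | methyl 5-hydroxy-3-oxopentanoate | COC(=O)CC(=O)CCO | intermediate
6 | methyl 3-oxo-5-(triisopropylsilyloxy)pentanoate | COC(=O)CC(=O)CCO[Si](C(C)C)(C(C)C)C(C)C | intermediate
7 | methyl (2Z)-5-(triisopropylsilyloxy)-3-(trimethylsilyloxy)pent-2-enoate | COC(=O)/C=C(/CCO[Si](C(C)C)(C(C)C)C(C)C)O[Si](C)(C)C | intermediate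
8 | lithium dienolate of 7 (geometry not defined) | [Li+].COC([O-])=CC(O[Si](C)(C)C)=CCO[Si](C(C)C)(C(C)C)C(C)C | intermediate
9 | (1Z,3Z)-1-methoxy-1,3-bis(trimethylsilyloxy)-5-(triisopropylsilyloxy)penta-1,3-diene | CO/C(O[Si](C)(C)C)=C/C(O[Si](C)(C)C)=C/CO[Si](C(C)C)(C(C)C)C(C)C | intermediate
10 | 7-(triisopropylsilyloxy)-4-(trimethylsilyloxy)chromenylium trifluoromethanesulfonate | C[Si](C)(C)Oc1cc[o+]c2cc(O[Si](C(C)C)(C(C)C)C(C)C)ccc12.[O-]S(=O)(=O)C(F)(F)F | intermediate
11 | methyl 3-oxo-4-[4-oxo-7-(triisopropylsilyloxy)-3,4-dihydro-2H-chromen-2-yl]-5-(triisopropylsilyloxy)pentanoate (mixture of diastereomers, racemic) | COC(=O)CC(=O)C(CO[Si](C(C)C)(C(C)C)C(C)C)C1CC(=O)c2ccc(O[Si](C(C)C)(C(C)C)C(C)C)cc2O1 | intermediate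
12 | 7-hydroxy-3-(triisopropylsilyloxy)-8-[(triisopropylsilyloxy)methyl]-6H-benzo[c]chromen-6-one | O=C1Oc2cc(O[Si](C(C)C)(C(C)C)C(C)C)ccc2-c2ccc(CO[Si](C(C)C)(C(C)C)C(C)C)c(O)c21 | intermediate
13 | 6-oxo-3-(triisopropylsilyloxy)-8-[(triisopropylsilyloxy)methyl]-6H-benzo[c]chromen-7-yl trifluoromethanesulfonate | O=C1Oc2cc(O[Si](C(C)C)(C(C)C)C(C)C)ccc2-c2ccc(CO[Si](C(C)C)(C(C)C)C(C)C)c(OS(=O)(=O)C(F)(F)F)c21 | intermediate
14 | 4-iodophenol | Oc1ccc(I)cc1 | starting material
15 | (4-iodophenoxy)triisopropylsilane | CC(C)[Si](Oc1ccc(I)cc1)(C(C)C)C(C)C | intermediate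
16 | triisopropyl{4-[(trimethylsilyl)ethynyl]phenoxy}silane | C[Si](C)(C)C#Cc1ccc(O[Si](C(C)C)(C(C)C)C(C)C)cc1 | intermediate
17 | (4-ethynylphenoxy)triisopropylsilane | C#Cc1ccc(O[Si](C(C)C)(C(C)C)C(C)C)cc1 | intermediate
18 | 3-(triisopropylsilyloxy)-8-[(triisopropylsilyloxy)methyl]-7-{[4-(triisopropylsilyloxy)phenyl]ethynyl}-6H-benzo[c]chromen-6-one | O=C1Oc2cc(O[Si](C(C)C)(C(C)C)C(C)C)ccc2-c2ccc(CO[Si](C(C)C)(C(C)C)C(C)C)c(C#Cc3ccc(O[Si](C(C)C)(C(C)C)C(C)C)cc3)c21 | intermediate
19 | 4-bromophenol | Oc1ccc(Br)cc1 | starting material
20 | (4-bromophenoxy)triisopropylsilane | CC(C)[Si](Oc1ccc(Br)cc1)(C(C)C)C(C)C | intermediate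
21 | [4-(triisopropylsilyloxy)phenyl]lithium | [Li]c1ccc(O[Si](C(C)C)(C(C)C)C(C)C)cc1 | intermediate
22 | lithium phenolate of {6-[2-hydroxy-4-(triisopropylsilyloxy)phenyl]-3-[(triisopropylsilyloxy)methyl]-2-{[4-(triisopropylsilyloxy)phenyl]ethynyl}phenyl}[4-(triisopropylsilyloxy)phenyl]methanone | [Li+].[O-]c1cc(O[Si](C(C)C)(C(C)C)C(C)C)ccc1-c1ccc(CO[Si](C(C)C)(C(C)C)C(C)C)c(C#Cc2ccc(O[Si](C(C)C)(C(C)C)C(C)C)cc2)c1C(=O)c1ccc(O[Si](C(C)C)(C(C)C)C(C)C)cc1 | intermediate
23 | {6-[2-hydroxy-4-(triisopropylsilyloxy)phenyl]-3-[(triisopropylsilyloxy)methyl]-2-{[4-(triisopropylsilyloxy)phenyl]ethynyl}phenyl}bis[4-(triisopropylsilyloxy)phenyl]methanol | Oc1cc(O[Si](C(C)C)(C(C)C)C(C)C)ccc1-c1ccc(CO[Si](C(C)C)(C(C)C)C(C)C)c(C#Cc2ccc(O[Si](C(C)C)(C(C)C)C(C)C)cc2)c1C(O)(c1ccc(O[Si](C(C)C)(C(C)C)C(C)C)cc1)c1ccc(O[Si](C(C)C)(C(C)C)C(C)C)cc1 | intermediate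
24 | {6-(2,4-dihydroxyphenyl)-3-(hydroxymethyl)-2-[(4-hydroxyphenyl)ethynyl]phenyl}bis(4-hydroxyphenyl)methanol | OCc1ccc(-c2ccc(O)cc2O)c(C(O)(c2ccc(O)cc2)c2ccc(O)cc2)c1C#Cc1ccc(O)cc1 | intermediate
25 | selaginellin F, 4-[{6-(2,4-dihydroxyphenyl)-3-(hydroxymethyl)-2-[(4-hydroxyphenyl)ethynyl]phenyl}(4-hydroxyphenyl)methylidene]cyclohexa-2,5-dien-1-one (no stereocentre) | O=C1C=CC(=C(c2ccc(O)cc2)c2c(-c3ccc(O)cc3O)ccc(CO)c2C#Cc2ccc(O)cc2)C=C1 | target

## Step count and least certain steps

Total step count: 14. Longest linear sequence: 9 steps (steps 2, 3, 4, 5, 6, 7, 11, 13, 14, from 3 to 25).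

**Step 6 (key step).** The most likely failures are two. The conjugate addition may be slow, because the attacking terminal carbon of 9 carries the CH2OSi substituent, so that hydrolysis of the diene wins. In the amine stage, silanol may be lost from the β-silyloxy ketone of 11 (E1cB) before ring A closes.
Fallback, from 3 and 2, returning at 12: the C8 carbon is introduced after the ring synthesis.
- 3 is silylated as in step 4 to methyl (2Z)-3-(trimethylsilyloxy)but-2-enoate F1 and as in step 5 to the parent diene (1Z)-1-methoxy-1,3-bis(trimethylsilyloxy)buta-1,3-diene F2, which has no β-leaving group and an unhindered terminus.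
- Under the conditions of step 6, F2 and 2 should give, through 10 and methyl 3-oxo-4-[4-oxo-7-(triisopropylsilyloxy)-3,4-dihydro-2H-chromen-2-yl]butanoate F3, 7-hydroxy-3-(triisopropylsilyloxy)-6H-benzo[c]chromen-6-one F4.
- Magnesium-mediated ortho-formylation (MgCl2, NEt3, paraformaldehyde, MeCN, reflux) can only reach C8 and should give 7-hydroxy-6-oxo-3-(triisopropylsilyloxy)-6H-benzo[c]chromene-8-carbaldehyde F5.
- NaBH4 in THF/MeOH at 0 °C should reduce the aldehyde to 7-hydroxy-8-(hydroxymethyl)-3-(triisopropylsilyloxy)-6H-benzo[c]chromen-6-one F6.
- i-Pr3SiCl (1.05 equiv) and imidazole at 0 °C should silylate the primary alcohol in preference to the hydrogen-bonded phenol and give 12.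

**Step 5.** The lithium dienolate 8 has a silyloxy group β to its γ-carbon; expulsion of silanolate and hydrolysis of the moisture-sensitive product during handling are the main dangers.
Fallback, from 6, returning at 9: the strong-base pathway is replaced by soft enolisation. 6 is treated with Me3SiOTf (2.2 equiv) and NEt3 (2.5 equiv) in diethyl ether at 0 °C, so that both enol ethers form by deprotonation of O-silylated carbonyl groups and no carbanion β to the leaving group is generated. 7 and 8 are bypassed and no compound outside the compound list is made (F0).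

**Step 11.** The triflate carbon has two ortho substituents, so oxidative addition and transmetalation may be slow; cleavage of the S–O bond back to 12 and oxidative dimerisation of 17 would then take over.
Fallback, from 13, returning at 18: the coupling is split into two easier bond formations.
- Stille coupling of 13 with Bu3SnC≡CH (Pd(PPh3)4, LiCl, 1,4-dioxane, 90 °C) brings in the smallest possible alkyne without copper and should give 7-ethynyl-3-(triisopropylsilyloxy)-8-[(triisopropylsilyloxy)methyl]-6H-benzo[c]chromen-6-one F7.
- Sonogashira coupling of F7 with the reactive aryl iodide 15 (PdCl2(PPh3)2, CuI, NEt3, THF, 20 °C) should give 18.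

**Step 13.** The reaction may stop after the first addition: the phenolate of 22 can close onto the ketone to a cyclic hemiketal alkoxide, and the ketone is shielded by an aryl ring and an alkyne, so the second addition may fail.
Fallback, from 18 and 21, returning at 25: the two additions are separated and the phenolate is capped.
- 18 is treated with 21 (1.1 equiv) at −78 → −40 °C, and the phenolate 22 is trapped in the same flask with i-Pr3SiOTf to give {6-[2,4-bis(triisopropylsilyloxy)phenyl]-3-[(triisopropylsilyloxy)methyl]-2-{[4-(triisopropylsilyloxy)phenyl]ethynyl}phenyl}[4-(triisopropylsilyloxy)phenyl]methanone F8, which cannot close to a hemiketal.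
- A second charge of 21 (2 equiv, −78 → 20 °C) should give {6-[2,4-bis(triisopropylsilyloxy)phenyl]-3-[(triisopropylsilyloxy)methyl]-2-{[4-(triisopropylsilyloxy)phenyl]ethynyl}phenyl}bis[4-(triisopropylsilyloxy)phenyl]methanol F9.
- The conditions of step 14 then remove six silyl groups instead of five and lead through 24 to 25.

**Step 14.** The primary silyl ether is cleaved far more slowly than the aryl silyl ethers under buffered fluoride. The quinone methide, which forms as soon as the para oxygens are free, is then exposed for a long time to fluoride and phenols (1,6-addition, oligomerisation, closure of the ring D hydroxyl onto Cq). If the buffer is omitted to gain speed, base-induced addition of the carbinol oxygen to the alkyne becomes possible.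
Fallback, from 18, returning at 25: the slow deprotection is moved to the robust lactone stage.
- Aqueous HF (48 %) in MeCN at 0 → 20 °C should cleave only the alkyl silyl ether of 18, since aryl silyl ethers resist acid, and give 8-(hydroxymethyl)-3-(triisopropylsilyloxy)-7-{[4-(triisopropylsilyloxy)phenyl]ethynyl}-6H-benzo[c]chromen-6-one F10.
- Treatment with 21 (4.5 equiv, one equivalent being consumed by the hydroxyl) should give, through the dilithium salt of {3-(hydroxymethyl)-6-[2-hydroxy-4-(triisopropylsilyloxy)phenyl]-2-{[4-(triisopropylsilyloxy)phenyl]ethynyl}phenyl}[4-(triisopropylsilyloxy)phenyl]methanone F11, the carbinol {3-(hydroxymethyl)-6-[2-hydroxy-4-(triisopropylsilyloxy)phenyl]-2-{[4-(triisopropylsilyloxy)phenyl]ethynyl}phenyl}bis[4-(triisopropylsilyloxy)phenyl]methanol F12.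
- F12 has only aryl silyl ethers, which buffered Bu4NF should remove within minutes at 0 °C; brief dilute acid then gives 25 through 24.

## Further compounds

F1 | step 6 | methyl (2Z)-3-(trimethylsilyloxy)but-2-enoate | COC(=O)/C=C(/C)O[Si](C)(C)C
F2 | step 6 | (1Z)-1-methoxy-1,3-bis(trimethylsilyloxy)buta-1,3-diene | CO/C(O[Si](C)(C)C)=C/C(=C)O[Si](C)(C)C
F3 | step 6 | methyl 3-oxo-4-[4-oxo-7-(triisopropylsilyloxy)-3,4-dihydro-2H-chromen-2-yl]butanoate (racemic) | COC(=O)CC(=O)CC1CC(=O)c2ccc(O[Si](C(C)C)(C(C)C)C(C)C)cc2O1
F4 | step 6 | 7-hydroxy-3-(triisopropylsilyloxy)-6H-benzo[c]chromen-6-one | O=C1Oc2cc(O[Si](C(C)C)(C(C)C)C(C)C)ccc2-c2cccc(O)c21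
F5 | step 6 | 7-hydroxy-6-oxo-3-(triisopropylsilyloxy)-6H-benzo[c]chromene-8-carbaldehyde | O=C1Oc2cc(O[Si](C(C)C)(C(C)C)C(C)C)ccc2-c2ccc(C=O)c(O)c21
F6 | step 6 | 7-hydroxy-8-(hydroxymethyl)-3-(triisopropylsilyloxy)-6H-benzo[c]chromen-6-one | O=C1Oc2cc(O[Si](C(C)C)(C(C)C)C(C)C)ccc2-c2ccc(CO)c(O)c21
F0 | step 5 | none | none
F7 | step 11 | 7-ethynyl-3-(triisopropylsilyloxy)-8-[(triisopropylsilyloxy)methyl]-6H-benzo[c]chromen-6-one | O=C1Oc2cc(O[Si](C(C)C)(C(C)C)C(C)C)ccc2-c2ccc(CO[Si](C(C)C)(C(C)C)C(C)C)c(C#C)c21
F8 | step 13 | {6-[2,4-bis(triisopropylsilyloxy)phenyl]-3-[(triisopropylsilyloxy)methyl]-2-{[4-(triisopropylsilyloxy)phenyl]ethynyl}phenyl}[4-(triisopropylsilyloxy)phenyl]methanone | O=C(c1ccc(O[Si](C(C)C)(C(C)C)C(C)C)cc1)c1c(-c2ccc(O[Si](C(C)C)(C(C)C)C(C)C)cc2O[Si](C(C)C)(C(C)C)C(C)C)ccc(CO[Si](C(C)C)(C(C)C)C(C)C)c1C#Cc1ccc(O[Si](C(C)C)(C(C)C)C(C)C)cc1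
F9 | step 13 | {6-[2,4-bis(triisopropylsilyloxy)phenyl]-3-[(triisopropylsilyloxy)methyl]-2-{[4-(triisopropylsilyloxy)phenyl]ethynyl}phenyl}bis[4-(triisopropylsilyloxy)phenyl]methanol | OC(c1ccc(O[Si](C(C)C)(C(C)C)C(C)C)cc1)(c1ccc(O[Si](C(C)C)(C(C)C)C(C)C)cc1)c1c(-c2ccc(O[Si](C(C)C)(C(C)C)C(C)C)cc2O[Si](C(C)C)(C(C)C)C(C)C)ccc(CO[Si](C(C)C)(C(C)C)C(C)C)c1C#Cc1ccc(O[Si](C(C)C)(C(C)C)C(C)C)cc1
F10 | step 14 | 8-(hydroxymethyl)-3-(triisopropylsilyloxy)-7-{[4-(triisopropylsilyloxy)phenyl]ethynyl}-6H-benzo[c]chromen-6-one | O=C1Oc2cc(O[Si](C(C)C)(C(C)C)C(C)C)ccc2-c2ccc(CO)c(C#Cc3ccc(O[Si](C(C)C)(C(C)C)C(C)C)cc3)c21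
F11 | step 14 | dilithium salt of {3-(hydroxymethyl)-6-[2-hydroxy-4-(triisopropylsilyloxy)phenyl]-2-{[4-(triisopropylsilyloxy)phenyl]ethynyl}phenyl}[4-(triisopropylsilyloxy)phenyl]methanone | [Li+].[Li+].[O-]Cc1ccc(-c2ccc(O[Si](C(C)C)(C(C)C)C(C)C)cc2[O-])c(C(=O)c2ccc(O[Si](C(C)C)(C(C)C)C(C)C)cc2)c1C#Cc1ccc(O[Si](C(C)C)(C(C)C)C(C)C)cc1
F12 | step 14 | {3-(hydroxymethyl)-6-[2-hydroxy-4-(triisopropylsilyloxy)phenyl]-2-{[4-(triisopropylsilyloxy)phenyl]ethynyl}phenyl}bis[4-(triisopropylsilyloxy)phenyl]methanol | OCc1ccc(-c2ccc(O[Si](C(C)C)(C(C)C)C(C)C)cc2O)c(C(O)(c2ccc(O[Si](C(C)C)(C(C)C)C(C)C)cc2)c2ccc(O[Si](C(C)C)(C(C)C)C(C)C)cc2)c1C#Cc1ccc(O[Si](C(C)C)(C(C)C)C(C)C)cc1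
A1 | alternative 1 | {6-[2,4-bis(methoxymethoxy)phenyl]-3-[(methoxymethoxy)methyl]-2-{[4-(methoxymethoxy)phenyl]ethynyl}phenyl}bis[4-(methoxymethoxy)phenyl]methanol | COCOCc1ccc(-c2ccc(OCOC)cc2OCOC)c(C(O)(c2ccc(OCOC)cc2)c2ccc(OCOC)cc2)c1C#Cc1ccc(OCOC)cc1
A2 | alternative 1 | 4-chloro-1-[(methoxymethoxy)methyl]-2-{[4-(methoxymethoxy)phenyl]ethynyl}benzene | COCOCc1ccc(Cl)cc1C#Cc1ccc(OCOC)cc1
A3 | alternative 1 | [2,4-bis(methoxymethoxy)phenyl]lithium | [Li]c1ccc(OCOC)cc1OCOC
A4 | alternative 1 | bis[4-(methoxymethoxy)phenyl]methanone | COCOc1ccc(cc1)C(=O)c1ccc(OCOC)cc1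
A5 | alternative 2 | 8-[(tert-butyldimethylsilyloxy)methyl]-3-(methoxymethoxy)-7-{[4-(methoxymethoxy)phenyl]ethynyl}-9-(trimethylsilyl)-6H-benzo[c]chromen-6-one | O=C1Oc2cc(OCOC)ccc2-c2cc([Si](C)(C)C)c(CO[Si](C)(C)C(C)(C)C)c(C#Cc3ccc(OCOC)cc3)c21
A6 | alternative 2 | 2-ethynyl-5-(methoxymethoxy)phenyl 5-[4-(methoxymethoxy)phenyl]penta-2,4-diynoate | C#Cc1ccc(OCOC)cc1OC(=O)C#CC#Cc1ccc(OCOC)cc1
A7 | alternative 2 | tert-butyldimethyl{[3-(trimethylsilyl)prop-2-yn-1-yl]oxy}silane | C[Si](C)(C)C#CCO[Si](C)(C)C(C)(C)C
A8 | alternative 3 | methyl 6-(4-tert-butoxy-2-hydroxyphenyl)-3-[(tert-butyldimethylsilyloxy)methyl]-2-{[4-(methoxymethoxy)phenyl]ethynyl}benzoate | COC(=O)c1c(-c2ccc(OC(C)(C)C)cc2O)ccc(CO[Si](C)(C)C(C)(C)C)c1C#Cc1ccc(OCOC)cc1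
A9 | alternative 3 | methyl 3-[(tert-butyldimethylsilyloxy)methyl]-6-[(1E)-4-diazo-3-oxobut-1-en-1-yl]-2-{[4-(methoxymethoxy)phenyl]ethynyl}benzoate | COC(=O)c1c(/C=C/C(=O)C=[N+]=[N-])ccc(CO[Si](C)(C)C(C)(C)C)c1C#Cc1ccc(OCOC)cc1
A10 | alternative 3 | tert-butoxyethyne | C#COC(C)(C)C
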